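## Retrosynthetic overview

1. Target ⇐ C‑formylation of the exocyclic carbon of a 2‑alkylidene‑5,5‑dimethyl‑2,5‑dihydrofuran, with hydrolysis of the acid and ketone protecting groups in the same pot.
2. The dihydrofuran (the only ring of the target, made last) ⇐ Ag‑catalysed ring expansion of a 3,3‑dimethyl‑2‑alkynyloxirane (oxirane → 2,5‑dihydrofuran).
3. Alkynyloxirane chain ⇐ ester reduction and acid protection ⇐ enantioselective Michael addition of a β,γ‑unsaturated acid enediolate to a skipped enynoate; this sets C‑2 and C‑3.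
4. Acid ⇐ diketene + Grignard reagent of ketal‑protected 5‑chloropentan‑2‑one. Enynoate ⇐ 3‑ethynyl‑2,2‑dimethyloxirane + methyl 4‑bromocrotonate; oxirane ⇐ 2‑chloro‑2‑methylpropanal + ethynylmagnesium bromide.
5. Ring order: oxirane (step 3, temporary) → dihydrofuran (step 8).

Assumptions:
- The oxirane carbon of 9, 11 and 13–15 is carried as a 1:1 mixture of configurations (left unspecified in the SMILES); it becomes sp2 in step 8.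
- TA = N1,N3‑bis[1‑phenyl‑2‑(piperidin‑1‑yl)ethyl]propane‑1,3‑diamine, a C2‑symmetric chiral tetraamine; the antipode that delivers the 2R acid is used and is recovered.
- C‑2/C‑3 refer to the pentanoic acid numbering of the target, which is (2R,3S,4E).

## Route

Step 1
Reactants: 1 5‑chloropentan‑2‑one
Product: 2 2‑(3‑chloropropyl)‑2‑methyl‑1,3‑dioxolane
Conditions: HOCH2CH2OH (1.5 equiv), p‑TsOH·H2O (1 mol%), PhMe, reflux, Dean–Stark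
Reagents that add atoms: ethylene glycol OCCO
Why: Acid‑catalysed ketalisation masks the methyl ketone so that the Grignard, lithium amide and hydride steps cannot touch it; no stereocentre.

Step 2
Reactants: 2 2‑(3‑chloropropyl)‑2‑methyl‑1,3‑dioxolane; 3 diketene (4‑methylideneoxetan‑2‑one)
Product: 5 3‑methylidene‑6‑(2‑methyl‑1,3‑dioxolan‑2‑yl)hexanoic acid, via Grignard reagent 4 (not isolated)
Conditions: Mg, THF, 45 °C; then 3, NiCl2 (5 mol%), THF, −20 °C → rt; 1 M HCl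
Reagents that add atoms: none
Why: Nickel‑catalysed cross‑coupling of the Grignard reagent at the vinylic C–O bond of diketene (β‑lactone ring opening) gives the 3‑methylidene acid directly; no stereocentre.

Step 3
Reactants: 6 2‑chloro‑2‑methylpropanal; 7 ethynylmagnesium bromide
Product: 9 3‑ethynyl‑2,2‑dimethyloxirane (racemic), via chlorohydrin alkoxide 8 (not isolated)
Conditions: THF, −78 → 0 °C; then 2 M aq. NaOH, rt
Reagents that add atoms: none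
Why: 1,2‑Addition of the acetylide to the non‑enolisable α‑chloro aldehyde, then base closure of the chlorohydrin (intramolecular Williamson, Darzens‑type); the one stereocentre is racemic and is erased in step 8.

Step 4
Reactants: 9 3‑ethynyl‑2,2‑dimethyloxirane; 10 methyl (2E)‑4‑bromobut‑2‑enoate
Product: 11 methyl (2E)‑6‑(3,3‑dimethyloxiran‑2‑yl)hex‑2‑en‑5‑ynoate
Conditions: CuI (10 mol%), n‑Bu4NI (10 mol%), K2CO3 (1.5 equiv), DMF, 0 °C → rt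
Reagents that add atoms: none
Why: Copper(I)‑catalysed SN2 coupling of the terminal alkyne with the primary allylic bromide gives the skipped enyne with the E‑enoate retained; mild carbonate limits isomerisation.

Step 5
Reactants: 5 3‑methylidene‑6‑(2‑methyl‑1,3‑dioxolan‑2‑yl)hexanoic acid; 11 methyl (2E)‑6‑(3,3‑dimethyloxiran‑2‑yl)hex‑2‑en‑5‑ynoate
Product: 13 (2R,3S)‑3‑[3‑(3,3‑dimethyloxiran‑2‑yl)prop‑2‑yn‑1‑yl]‑5‑methoxy‑2‑[5‑(2‑methyl‑1,3‑dioxolan‑2‑yl)pent‑1‑en‑2‑yl]‑5‑oxopentanoic acid, via dilithium enediolate 12 (not isolated)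
Conditions: TA (1.05 equiv), n‑BuLi (4.0 equiv), THF, 0 °C; 5, −78 °C; then 11, −78 °C, 1 h; 1 M HCl
Reagents that add atoms: none
Why: Enantioselective Michael addition of the acid enediolate held in a mixed aggregate with the chiral lithium amide (traceless auxiliary): the aggregate shields one enolate face and sets C‑2 (R), the lithium‑bridged transition state with the E‑enoate is expected to give the 2,3‑anti adduct and set C‑3 (S), and α‑attack of the dienediolate keeps the 1,1‑disubstituted alkene.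

Step 6
Reactants: 13 (2R,3S)‑3‑[3‑(3,3‑dimethyloxiran‑2‑yl)prop‑2‑yn‑1‑yl]‑5‑methoxy‑2‑[5‑(2‑methyl‑1,3‑dioxolan‑2‑yl)pent‑1‑en‑2‑yl]‑5‑oxopentanoic acid
Product: 14 (2R,3S)‑3‑[3‑(3,3‑dimethyloxiran‑2‑yl)prop‑2‑yn‑1‑yl]‑2‑[5‑(2‑methyl‑1,3‑dioxolan‑2‑yl)pent‑1‑en‑2‑yl]‑5‑oxopentanoic acid
Conditions: DIBAL‑H (2.2 equiv), CH2Cl2, −78 °C; MeOH, aq. Rochelle salt
Reagents that add atoms: none
Why: Partial ester reduction (stable tetrahedral aluminate at −78 °C) while the acid is protected in situ as its aluminium carboxylate; at this temperature the alkynyloxirane is not reduced and the stereocentres are untouched.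

Step 7
Reactants: 14 (2R,3S)‑3‑[3‑(3,3‑dimethyloxiran‑2‑yl)prop‑2‑yn‑1‑yl]‑2‑[5‑(2‑methyl‑1,3‑dioxolan‑2‑yl)pent‑1‑en‑2‑yl]‑5‑oxopentanoic acid
Product: 15 methoxymethyl (2R,3S)‑3‑[3‑(3,3‑dimethyloxiran‑2‑yl)prop‑2‑yn‑1‑yl]‑2‑[5‑(2‑methyl‑1,3‑dioxolan‑2‑yl)pent‑1‑en‑2‑yl]‑5‑oxopentanoate
Conditions: MOMCl (1.2 equiv), i‑Pr2NEt (1.5 equiv), CH2Cl2, 0 °C
Reagents that add atoms: chloromethyl methyl ether COCCl
Why: O‑alkylation of the carboxylate (no acyl activation, so no epimerisation at C‑2) gives an acetal‑type ester that removes the nucleophilic CO2H before the silver and Vilsmeier steps and is cleaved by the final aqueous acid.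

Step 8
Reactants: 15 methoxymethyl (2R,3S)‑3‑[3‑(3,3‑dimethyloxiran‑2‑yl)prop‑2‑yn‑1‑yl]‑2‑[5‑(2‑methyl‑1,3‑dioxolan‑2‑yl)pent‑1‑en‑2‑yl]‑5‑oxopentanoate
Product: 16 methoxymethyl (2R,3R,4Z)‑4‑(5,5‑dimethylfuran‑2(5H)‑ylidene)‑2‑[5‑(2‑methyl‑1,3‑dioxolan‑2‑yl)pent‑1‑en‑2‑yl]‑3‑(2‑oxoethyl)butanoate
Conditions: AgOTf (5 mol%), AcOH (30 mol%), 4 Å MS, CH2Cl2, 0 °C → rt
Reagents that add atoms: none
Why: Proposed new method: Ag(I) π‑activates the alkyne while AcOH (relay) opens the oxirane anti at the propargylic carbon and leaves the tertiary C–O bond intact; the freed tertiary hydroxyl adds 5‑endo‑dig to the silver–alkyne and protodemetalation gives a 3‑acetoxy‑2,3‑dihydrofuran; its allylic acetate ionises to a 2H‑furanium ion which, because C‑5 is quaternary, cannot aromatise and loses the exocyclic α‑proton instead, giving the 2‑alkylidene‑2,5‑dihydrofuran and returning AcOH (net oxirane → dihydrofuran ring expansion that forms the ring of the target; Ag rather than Au is chosen so the 1,6‑enyne is not cycloisomerised); closest known reaction type: Ag/Au‑catalysed cycloisomerisation of 2‑alkynyloxiranes to furans, not shown for 3,3‑dialkyl oxiranes ending in an exocyclic alkene.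

Step 9
Reactants: 16 methoxymethyl (2R,3R,4Z)‑4‑(5,5‑dimethylfuran‑2(5H)‑ylidene)‑2‑[5‑(2‑methyl‑1,3‑dioxolan‑2‑yl)pent‑1‑en‑2‑yl]‑3‑(2‑oxoethyl)butanoate
Product: 18 (2R,3S,4E)‑4‑(5,5‑dimethylfuran‑2(5H)‑ylidene)‑5‑oxo‑3‑(2‑oxoethyl)‑2‑(6‑oxohept‑1‑en‑2‑yl)pentanoic acid, via iminium chloride 17 (not isolated)
Conditions: POCl3/DMF (1.3 equiv each), CH2Cl2, 0 °C; then 1 M HCl–THF (1:2), rt
Reagents that add atoms: N,N‑dimethylformamide CN(C)C=O; water O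
Why: Vilsmeier–Haack formylation at the nucleophilic exocyclic carbon of the dienol ether, then aqueous acid hydrolyses the iminium, the MOM ester and the dioxolane in one pot; the push–pull alkene equilibrates to the E isomer (formyl anti to ring O, branched chain syn to O) and C‑2/C‑3 are not epimerised under acid.

## Compound list

1 | 5‑chloropentan‑2‑one | CC(=O)CCCCl | starting material
2 | 2‑(3‑chloropropyl)‑2‑methyl‑1,3‑dioxolane | CC1(CCCCl)OCCO1 | intermediate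
3 | diketene (4‑methylideneoxetan‑2‑one) | C=C1CC(=O)O1 | starting material
4 | chloro[3‑(2‑methyl‑1,3‑dioxolan‑2‑yl)propyl]magnesium | CC1(CCC[Mg]Cl)OCCO1 | intermediate
5 | 3‑methylidene‑6‑(2‑methyl‑1,3‑dioxolan‑2‑yl)hexanoic acid | C=C(CCCC1(C)OCCO1)CC(=O)O | intermediate
6 | 2‑chloro‑2‑methylpropanal | CC(C)(Cl)C=O | starting material
7 | ethynylmagnesium bromide | C#C[Mg]Br | starting material
8 | bromomagnesium 4‑chloro‑4‑methylpent‑1‑yn‑3‑olate | CC(C)(Cl)C(C#C)O[Mg]Br | intermediate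
9 | 3‑ethynyl‑2,2‑dimethyloxirane (racemic) | CC1(C)OC1C#C | intermediate
10 | methyl (2E)‑4‑bromobut‑2‑enoate | COC(=O)/C=C/CBr | starting material
11 | methyl (2E)‑6‑(3,3‑dimethyloxiran‑2‑yl)hex‑2‑en‑5‑ynoate | COC(=O)/C=C/CC#CC1OC1(C)C | intermediate
12 | dilithium 3‑methylidene‑6‑(2‑methyl‑1,3‑dioxolan‑2‑yl)hex‑1‑ene‑1,1‑bis(olate) | C=C(CCCC1(C)OCCO1)C=C([O-])[O-].[Li+].[Li+] | intermediate
13 | (2R,3S)‑3‑[3‑(3,3‑dimethyloxiran‑2‑yl)prop‑2‑yn‑1‑yl]‑5‑methoxy‑2‑[5‑(2‑methyl‑1,3‑dioxolan‑2‑yl)pent‑1‑en‑2‑yl]‑5‑oxopentanoic acid | C=C(CCCC1(C)OCCO1)[C@H](C(=O)O)[C@H](CC(=O)OC)CC#CC1OC1(C)C | intermediate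
14 | (2R,3S)‑3‑[3‑(3,3‑dimethyloxiran‑2‑yl)prop‑2‑yn‑1‑yl]‑2‑[5‑(2‑methyl‑1,3‑dioxolan‑2‑yl)pent‑1‑en‑2‑yl]‑5‑oxopentanoic acid | C=C(CCCC1(C)OCCO1)[C@H](C(=O)O)[C@H](CC=O)CC#CC1OC1(C)C | intermediate
15 | methoxymethyl (2R,3S)‑3‑[3‑(3,3‑dimethyloxiran‑2‑yl)prop‑2‑yn‑1‑yl]‑2‑[5‑(2‑methyl‑1,3‑dioxolan‑2‑yl)pent‑1‑en‑2‑yl]‑5‑oxopentanoate | C=C(CCCC1(C)OCCO1)[C@H](C(=O)OCOC)[C@H](CC=O)CC#CC1OC1(C)C | intermediate
16 | methoxymethyl (2R,3R,4Z)‑4‑(5,5‑dimethylfuran‑2(5H)‑ylidene)‑2‑[5‑(2‑methyl‑1,3‑dioxolan‑2‑yl)pent‑1‑en‑2‑yl]‑3‑(2‑oxoethyl)butanoate | C=C(CCCC1(C)OCCO1)[C@H](C(=O)OCOC)[C@H](CC=O)/C=C1/C=CC(C)(C)O1 | intermediate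
17 | methoxymethyl (2R,3S,4E)‑5‑(dimethyliminio)‑4‑(5,5‑dimethylfuran‑2(5H)‑ylidene)‑2‑[5‑(2‑methyl‑1,3‑dioxolan‑2‑yl)pent‑1‑en‑2‑yl]‑3‑(2‑oxoethyl)pentanoate chloride | C=C(CCCC1(C)OCCO1)[C@H](C(=O)OCOC)[C@H](CC=O)/C(C=[N+](C)C)=C1/C=CC(C)(C)O1.[Cl-] | intermediate
18 | (2R,3S,4E)‑4‑(5,5‑dimethylfuran‑2(5H)‑ylidene)‑5‑oxo‑3‑(2‑oxoethyl)‑2‑(6‑oxohept‑1‑en‑2‑yl)pentanoic acid | C=C(CCCC(C)=O)[C@H](C(=O)O)[C@H](CC=O)/C(C=O)=C1/C=CC(C)(C)O1 | target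

## Step count and risks

Total steps: 9. Longest linear sequence: 7 (steps 1, 2, 5, 6, 7, 8, 9).

Three steps most likely to fail:

**Step 5 (Michael addition).** The γ‑CH2 of 11 is both allylic and propargylic, so proton transfer to the enediolate may compete. The anti sense and the choice of amine antipode rest on analogy to simpler acid/enoate pairs. Fallback, setting out from 5 (as enediolate 12) and returning at 14: 12 is added under the same chiral lithium amide to commercial 5,6‑dihydro‑2H‑pyran‑2‑one, a cyclic enoate without a propargylic CH2, to give (2R)‑3‑methylidene‑6‑(2‑methyl‑1,3‑dioxolan‑2‑yl)‑2‑[(4R)‑2‑oxooxan‑4‑yl]hexanoic acid F1. DIBAL‑H (2.2 equiv, −78 °C) reduces the lactone to (2R)‑2‑[(4R)‑2‑hydroxyoxan‑4‑yl]‑3‑methylidene‑6‑(2‑methyl‑1,3‑dioxolan‑2‑yl)hexanoic acid F2. Ohira–Bestmann homologation (dimethyl (1‑diazo‑2‑oxopropyl)phosphonate, K2CO3, MeOH) converts the lactol carbon into the alkyne of (2R,3S)‑3‑(2‑hydroxyethyl)‑2‑[5‑(2‑methyl‑1,3‑dioxolan‑2‑yl)pent‑1‑en‑2‑yl]hex‑5‑ynoic acid F3. Its trianion (EtMgBr, 3.1 equiv) is added to 6 and closed with aq. NaOH as in step 3 to give (2R,3S)‑6‑(3,3‑dimethyloxiran‑2‑yl)‑3‑(2‑hydroxyethyl)‑2‑[5‑(2‑methyl‑1,3‑dioxolan‑2‑yl)pent‑1‑en‑2‑yl]hex‑5‑ynoic acid F4. Dess–Martin oxidation (NaHCO3, CH2Cl2) of the primary alcohol gives 14.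

**Step 8 (proposed ring expansion).** Risks are acid‑induced opening at the tertiary oxirane carbon (Meinwald‑type rearrangement), slow 5‑endo closure, and acid lability of 16. Fallback with known chemistry (cycloisomerisation of a (Z)‑enynol, no oxirane), setting out from 5 (as 12) and returning at 16: commercial ethyl (Z)‑3‑iodoacrylate and MeMgBr (2.2 equiv, Et2O, −78 → 0 °C) give (3Z)‑4‑iodo‑2‑methylbut‑3‑en‑2‑ol F5. Sonogashira coupling with methyl (2E)‑pent‑2‑en‑4‑ynoate (PdCl2(PPh3)2, CuI, Et3N) gives methyl (2E,6Z)‑8‑hydroxy‑8‑methylnona‑2,6‑dien‑4‑ynoate F6. Michael addition of 12 to F6 (its hydroxyl first deprotonated with 1 equiv LiHMDS) under the step‑5 conditions gives (2R,3S)‑3‑[(3Z)‑5‑hydroxy‑5‑methylhex‑3‑en‑1‑yn‑1‑yl]‑5‑methoxy‑2‑[5‑(2‑methyl‑1,3‑dioxolan‑2‑yl)pent‑1‑en‑2‑yl]‑5‑oxopentanoic acid F7. DIBAL‑H at −78 °C gives (2R,3S)‑3‑[(3Z)‑5‑hydroxy‑5‑methylhex‑3‑en‑1‑yn‑1‑yl]‑2‑[5‑(2‑methyl‑1,3‑dioxolan‑2‑yl)pent‑1‑en‑2‑yl]‑5‑oxopentanoic acid F8. MOMCl/i‑Pr2NEt gives methoxymethyl (2R,3S)‑3‑[(3Z)‑5‑hydroxy‑5‑methylhex‑3‑en‑1‑yn‑1‑yl]‑2‑[5‑(2‑methyl‑1,3‑dioxolan‑2‑yl)pent‑1‑en‑2‑yl]‑5‑oxopentanoate F9. AgOTf (5 mol%, CH2Cl2, rt) then effects 5‑exo‑dig addition of the tertiary hydroxyl to the alkyne (anti addition, Z alkene), giving 16.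

**Step 9 (formylation and global hydrolysis).** The exocyclic carbon is hindered, the free aldehyde may react with the Vilsmeier reagent, and 16 is acid‑sensitive. Fallback, setting out from 16 and returning at 18: NIS (NaHCO3, CH2Cl2, −40 °C, then Et3N) iodinates the exocyclic carbon to give methoxymethyl (2R,3S,4E)‑4‑(5,5‑dimethylfuran‑2(5H)‑ylidene)‑4‑iodo‑2‑[5‑(2‑methyl‑1,3‑dioxolan‑2‑yl)pent‑1‑en‑2‑yl]‑3‑(2‑oxoethyl)butanoate F10. Palladium‑catalysed reductive carbonylation (Pd(PPh3)4, CO 1 atm, Bu3SnH by slow addition, THF, 50 °C) gives methoxymethyl (2R,3S,4E)‑4‑(5,5‑dimethylfuran‑2(5H)‑ylidene)‑5‑oxo‑2‑[5‑(2‑methyl‑1,3‑dioxolan‑2‑yl)pent‑1‑en‑2‑yl]‑3‑(2‑oxoethyl)pentanoate F11. 1 M HCl–THF at rt then removes the MOM ester and the dioxolane to give 18.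

## Further compounds

F1 | step 5 | (2R)‑3‑methylidene‑6‑(2‑methyl‑1,3‑dioxolan‑2‑yl)‑2‑[(4R)‑2‑oxooxan‑4‑yl]hexanoic acid | C=C(CCCC1(C)OCCO1)[C@H](C(=O)O)[C@@H]1CCOC(=O)C1
F2 | step 5 | (2R)‑2‑[(4R)‑2‑hydroxyoxan‑4‑yl]‑3‑methylidene‑6‑(2‑methyl‑1,3‑dioxolan‑2‑yl)hexanoic acid | C=C(CCCC1(C)OCCO1)[C@H](C(=O)O)[C@@H]1CCOC(O)C1
F3 | step 5 | (2R,3S)‑3‑(2‑hydroxyethyl)‑2‑[5‑(2‑methyl‑1,3‑dioxolan‑2‑yl)pent‑1‑en‑2‑yl]hex‑5‑ynoic acid | C=C(CCCC1(C)OCCO1)[C@H](C(=O)O)[C@H](CCO)CC#C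
F4 | step 5 | (2R,3S)‑6‑(3,3‑dimethyloxiran‑2‑yl)‑3‑(2‑hydroxyethyl)‑2‑[5‑(2‑methyl‑1,3‑dioxolan‑2‑yl)pent‑1‑en‑2‑yl]hex‑5‑ynoic acid | C=C(CCCC1(C)OCCO1)[C@H](C(=O)O)[C@H](CCO)CC#CC1OC1(C)C
F5 | step 8 | (3Z)‑4‑iodo‑2‑methylbut‑3‑en‑2‑ol | CC(C)(O)/C=C\I
F6 | step 8 | methyl (2E,6Z)‑8‑hydroxy‑8‑methylnona‑2,6‑dien‑4‑ynoate | COC(=O)/C=C/C#C/C=C\C(C)(C)O
F7 | step 8 | (2R,3S)‑3‑[(3Z)‑5‑hydroxy‑5‑methylhex‑3‑en‑1‑yn‑1‑yl]‑5‑methoxy‑2‑[5‑(2‑methyl‑1,3‑dioxolan‑2‑yl)pent‑1‑en‑2‑yl]‑5‑oxopentanoic acid | C=C(CCCC1(C)OCCO1)[C@H](C(=O)O)[C@H](CC(=O)OC)C#C/C=C\C(C)(C)O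
F8 | step 8 | (2R,3S)‑3‑[(3Z)‑5‑hydroxy‑5‑methylhex‑3‑en‑1‑yn‑1‑yl]‑2‑[5‑(2‑methyl‑1,3‑dioxolan‑2‑yl)pent‑1‑en‑2‑yl]‑5‑oxopentanoic acid | C=C(CCCC1(C)OCCO1)[C@H](C(=O)O)[C@H](CC=O)C#C/C=C\C(C)(C)O
F9 | step 8 | methoxymethyl (2R,3S)‑3‑[(3Z)‑5‑hydroxy‑5‑methylhex‑3‑en‑1‑yn‑1‑yl]‑2‑[5‑(2‑methyl‑1,3‑dioxolan‑2‑yl)pent‑1‑en‑2‑yl]‑5‑oxopentanoate | C=C(CCCC1(C)OCCO1)[C@H](C(=O)OCOC)[C@H](CC=O)C#C/C=C\C(C)(C)O
F10 | step 9 | methoxymethyl (2R,3S,4E)‑4‑(5,5‑dimethylfuran‑2(5H)‑ylidene)‑4‑iodo‑2‑[5‑(2‑methyl‑1,3‑dioxolan‑2‑yl)pent‑1‑en‑2‑yl]‑3‑(2‑oxoethyl)butanoate | C=C(CCCC1(C)OCCO1)[C@H](C(=O)OCOC)[C@H](CC=O)/C(I)=C1/C=CC(C)(C)O1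
F11 | step 9 | methoxymethyl (2R,3S,4E)‑4‑(5,5‑dimethylfuran‑2(5H)‑ylidene)‑5‑oxo‑2‑[5‑(2‑methyl‑1,3‑dioxolan‑2‑yl)pent‑1‑en‑2‑yl]‑3‑(2‑oxoethyl)pentanoate | C=C(CCCC1(C)OCCO1)[C@H](C(=O)OCOC)[C@H](CC=O)/C(C=O)=C1/C=CC(C)(C)O1
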